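The numbers in the tables stem from a simulated flask from invented constants; scatter was added.

Where does the ratio of target to isomer of the product stand in the flask, early and late?

| flask | starting material | protic impurity | catalyst | remark | time |
|---|---|---|---|---|---|
| violet | 0.50 M | 0.020 M | 2 mM | run made earlier |  |
| teal | 0.75 M | 0.020 M | 2 mM | run made earlier |  |
| flask | 1.0 M | 0.0200 M | 2.0 mM |  | 10 min |

- violet (time / min: target / %, isomer of the product / %, starting material / %): 0.500: 2.4, 4.5, 91.1; 1.50: 8.9, 11.0, 77.7; 3.00: 16.3, 19.7, 63.3; 4.00: 19.9, 21.6, 56.9; 6.00: 25.4, 26.4, 46.7
- teal (time / min: target / %, isomer of the product / %, starting material / %): 0.500: 3.5, 4.3, 92.3; 1.50: 8.6, 11.7, 78.2; 3.00: 15.9, 20.2, 64.4; 4.00: 19.2, 22.5, 56.8; 6.00: 25.8, 27.4, 47.7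

(readings scatter by 0.5 percentage points)

* ratio of target to isomer of the product at 8.0 s
* ratio of target to isomer of the product at 10 min

- what was read earlier has a scatter of 0.5 percentage points, one standard deviation

The violet and teal runs end at 46.7% and 47.7% starting material although their charges differ, so I treat them as one curve and read from their mean a half-life h = 5.54 min. For the flask at 10 min I get 1.81, where n, the half-lives elapsed, is catalyst charge times time over the runs' catalyst charge times h. Equal n marks the same place on the curve, provided the rate follows the catalyst.

At 8.0 s the flask stands at n = 0.0241, nearest the first readings at n = 0.0903, where summed target over summed isomer of both runs gives 0.670. The same ratio is 0.887 at n = 0.722 and 0.952 at n = 1.08; a straight line carried on to 1.81 gives 1.08. Is one number enough? The first readings give a half-life of 4.00 min, shorter than h, so n is a position on the curve, not a decay law, and the late figure is an extrapolation.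

The forecast says 0.68 and 1.1, holding that “the isomer channel fades”.

The flask gives 0.661 and 1.09.

    starting material + catalyst ⇌ target + catalyst, rate k1*[starting material]*[catalyst] forward; the back reaction follows from the equilibrium constant (K = 1.20, k = 33.2 M⁻¹ min⁻¹)
    target + catalyst ⇌ isomer of the product + catalyst, rate k2*[catalyst]*[target] forward; the back reaction follows from the equilibrium constant (K = 0.830, k = 53.7 M⁻¹ min⁻¹)
    isomer of the product + catalyst ⇌ starting material + catalyst, rate k3*[catalyst]*[isomer of the product] forward; the back reaction follows from the equilibrium constant (k = 51.1 M⁻¹ min⁻¹)
    starting material + protic impurity → quenched substrate (k = 0.269 M⁻¹ min⁻¹)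

In the flask at 1.00 min, the isomer of the product stands at 8.65% and leads the target at 6.19%; the starting material stands at 84.7%. Target and isomer of the product draw level in the flask at 6.89 min, n = 1.24, and at n = 1.81 the flask holds 32.0% target and 29.5% isomer of the product.

The neighbour with 8.0 × 10⁻⁴ M catalyst reaches n = 0.722, the place of the readings at 4.00 min and below the level point, so n gives 0.887. The computed ratio in that neighbour is 0.880, from 19.7% target and 22.3% isomer of the product.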